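**Retrosynthetic overview**
Numbering per half: ring B = C1(Me), C2, C3, C4(iPr, its CH = C11); ring A = C4a, C5, C6(Me), C7(O), C8, C8a; the halves are joined C8–C8′. The strategy rests on the isopropyl-bearing C4 next to the C3 methylene in each ring B. With OH added at C3 and a C11 methyl turned into =CH2, the C3–C4 bond opens by a retro carbonyl-ene reaction. This gives a C3 aldehyde and a C4=C11 dimethylalkene on C4a.
End game: the isopropenyl groups are saturated first, C3–OH is then removed by a radical deoxygenation, and the C7 methyl ethers are cleaved last.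
The open biaryl dialdehyde comes from a C4a bromide (Suzuki coupling with a 2-methylprop-1-enyl boronate). Its C1 centre is set by copper-catalysed asymmetric methyl addition to a bis(enethioate).
The C8–C8′ bond is made first by Ullmann coupling. Ring order: both rings A are bought, then the biaryl bond is made, then both rings B are closed together in the key step.

Key step: step 10

Assumption 1: the target string leaves the C8–C8′ axis undefined. The tetra-ortho-substituted axis forms as a racemate in step 2, so from 10 onward each compound is a pair of atropisomers with identical carbon stereocentres. Both fit the string, and they can be separated by chromatography at 11 or 17 if a single one is wanted.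
Assumption 2: the Tol-BINAP antipode used in step 5 is the one that gives the S centre. It is to be fixed by a trial run on a simple β-aryl enethioate, both antipodes being commercial.

**Step 1**
Reactants: 1 5-bromo-2-methylanisole
Product: 3 1-bromo-2-iodo-3-methoxy-4-methylbenzene, via aryllithium 2 (not isolated)
Conditions: LDA (1.1 equiv), THF, −78 °C; I2, THF, −78 °C → rt
Reagents that add atoms: iodine, II
Why: Directed ortho-metalation followed by an iodine quench, in which the ring C–H flanked by OMe and Br is by far the most acidic and holding the aryllithium at −78 °C keeps LiBr loss to the aryne slow until iodine traps it.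

**Step 2**
Reactants: 3 1-bromo-2-iodo-3-methoxy-4-methylbenzene (two molecules)
Product: 4 2,2′-dibromo-6,6′-dimethoxy-5,5′-dimethylbiphenyl (racemic axis)
Conditions: activated Cu bronze (4 equiv), DMF, 130 °C
Reagents that add atoms: none
Why: Ullmann homocoupling, in which copper metal inserts into the weak C–I bond well before C–Br, so the hindered C8–C8′ bond is forged while the partners are still small and both C8a bromines are kept as handles.

**Step 3**
Reactants: 4 2,2′-dibromo-6,6′-dimethoxy-5,5′-dimethylbiphenyl
Product: 6 6,6′-dimethoxy-5,5′-dimethylbiphenyl-2,2′-dicarbaldehyde, via dilithiobiaryl 5 (not isolated)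
Conditions: n-BuLi (2.3 equiv), THF, −78 °C; DMF, −78 °C → rt; 1 M HCl
Reagents that add atoms: N,N-dimethylformamide, CN(C)C=O
Why: Double bromine–lithium exchange and Bouveault-type formylation, where exchange at −78 °C outruns any attack on the ethers and the carbon delivered by DMF becomes C1 of each half.

**Step 4**
Reactants: 6 6,6′-dimethoxy-5,5′-dimethylbiphenyl-2,2′-dicarbaldehyde; 7 S-ethyl 2-(diethoxyphosphoryl)ethanethioate
Product: 8 S,S′-diethyl (2E,2′E)-3,3′-(6,6′-dimethoxy-5,5′-dimethylbiphenyl-2,2′-diyl)bis(prop-2-enethioate)
Conditions: 7 (2.4 equiv), LiCl, DBU, MeCN/THF, 0 °C → rt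
Reagents that add atoms: none
Why: Horner–Wadsworth–Emmons olefination under Masamune–Roush conditions, in which the stabilised phosphonate gives the E alkenes and the LiCl/amine pair is mild enough to leave the thioesters intact.

**Step 5**
Reactants: 8 bis(enethioate); 9 methylmagnesium bromide
Product: 10 S,S′-diethyl (3S,3′S)-3,3′-(6,6′-dimethoxy-5,5′-dimethylbiphenyl-2,2′-diyl)bis(butanethioate)
Conditions: 9 (3 equiv), CuI (6 mol %), Tol-BINAP (6.6 mol %), t-BuOMe, −70 °C; 1 M HCl
Reagents that add atoms: none
Why: Copper-catalysed asymmetric conjugate addition of a Grignard reagent to an α,β-unsaturated thioester, in which the thioester is reactive enough for the sluggish methyl reagent, the CuI/Tol-BINAP catalyst (the variant suited to β-aryl acceptors) chooses the alkene face and sets C1 and C1′ as S, and two additions on one molecule push most stereochemical leakage into a separable S,R diastereomer.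

**Step 6**
Reactants: 10 bis(thioester)
Product: 11 (3S,3′S)-3,3′-(6,6′-dimethoxy-5,5′-dimethylbiphenyl-2,2′-diyl)bis(butan-1-ol)
Conditions: LiAlH4, THF, 0 °C → rt; aqueous NaOH work-up
Reagents that add atoms: none
Why: Hydride reduction of the thioesters to primary alcohols, which removes sulfur before the palladium step and leaves a group inert to NBS and aqueous base, while C1 lies β to the carbonyl and cannot epimerise.

**Step 7**
Reactants: 11 diol
Product: 12 (3S,3′S)-3,3′-(3,3′-dibromo-6,6′-dimethoxy-5,5′-dimethylbiphenyl-2,2′-diyl)bis(butan-1-ol) (Br on C4a and C4a′)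
Conditions: NBS (2.1 equiv), MeCN, 0 °C → rt, dark
Reagents that add atoms: N-bromosuccinimide, O=C1CCC(=O)N1Br
Why: Electrophilic aromatic bromination, where both positions ortho to the C7 methoxy group are blocked, so NBS in acetonitrile (ionic regime) should attack the para carbon C4a in preference to C5, which is only meta to oxygen.

**Step 8**
Reactants: 12 dibromo diol; 13 4,4,5,5-tetramethyl-2-(2-methylprop-1-en-1-yl)-1,3,2-dioxaborolane
Product: 14 (3S,3′S)-3,3′-[6,6′-dimethoxy-5,5′-dimethyl-3,3′-bis(2-methylprop-1-en-1-yl)biphenyl-2,2′-diyl]bis(butan-1-ol)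
Conditions: 13 (3 equiv), Pd(OAc)2 (5 mol %), SPhos (10 mol %), K3PO4, toluene/H2O, 90 °C
Reagents that add atoms: none
Why: Suzuki–Miyaura coupling, in which the electron-rich biarylphosphine lets zerovalent palladium insert into the electron-rich, mono-ortho-hindered C4a–Br bond, the alkenyl boronate delivers C4, C11 and both methyls in one piece, and free alcohols are tolerated.

**Step 9**
Reactants: 14 bis(alkenyl) diol
Product: 15 (3S,3′S)-3,3′-[6,6′-dimethoxy-5,5′-dimethyl-3,3′-bis(2-methylprop-1-en-1-yl)biphenyl-2,2′-diyl]bis(butanal)
Conditions: Dess–Martin periodinane (2.4 equiv), CH2Cl2, 0 °C → rt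
Reagents that add atoms: none
Why: Dess–Martin oxidation, whose near-neutral conditions stop at the aldehyde, leave the trisubstituted styrenes alone and cannot touch C1, which is not α to the carbonyl.

**Step 10**
Reactants: 15 biaryl dialdehyde
Product: 17 (1S,3S,4S,1′S,3′S,4′S)-7,7′-dimethoxy-1,1′,6,6′-tetramethyl-4,4′-di(prop-1-en-2-yl)-1,1′,2,2′,3,3′,4,4′-octahydro-8,8′-binaphthalene-3,3′-diol, via bis(aluminium alkoxide) 16 (not isolated)
Conditions: Me2AlCl (2.2 equiv, 1.1 per CHO), CH2Cl2, −78 → −20 °C; 1 M HCl
Reagents that add atoms: none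
Why: Me2AlCl binds each C3 aldehyde, C3 bonds to the alkene carbon C4 while a hydrogen of the C11 methyl trans to the arene passes to oxygen through a six-membered cyclic array, and the alcohol–aluminium complex then loses methane to give alkoxide 16, which removes the proton that could otherwise dehydrate or isomerise the product. The closest known reaction type is the Lewis-acid-promoted intramolecular carbonyl-ene cyclisation of citronellal to isopulegol (a type-one ene closure). Each ring B closes 6-exo-trig with respect to the C4=C11 bond (C4 in the ring, C11 and the carbonyl oxygen outside) through a half-chair fused to ring A. C4 is controlled by C1: peri strain with the C8 aryl group holds the C1 methyl pseudoaxial, and with the forming C4–C11 and C3–O bonds both equatorial in a trans-decalin-like array the isopropenyl group ends cis to the C1 methyl (4S) and the hydroxyl trans to the isopropenyl group (3S), the C3 centre being deleted later so that only the C1/C4 relation has to hold. The step needs bonding at C4 and not at C11, which is secured because only the C11 methyls carry transferable hydrogens, the ortho sec-alkyl group twists the alkene out of conjugation, the flanked C7 methoxy group is a weak donor, and about one equivalent of a mild Lewis acid per aldehyde keeps the process concerted, so that seven-membered closure through a C4 benzylic cation should not compete. The two closures are independent, each half reading its own C1 centre.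

**Step 11**
Reactants: 17 bis(isopropenyl) diol
Product: 18 (1S,3S,4S,1′S,3′S,4′S)-4,4′-diisopropyl-7,7′-dimethoxy-1,1′,6,6′-tetramethyl-1,1′,2,2′,3,3′,4,4′-octahydro-8,8′-binaphthalene-3,3′-diol
Conditions: H2 (3 atm), RhCl(PPh3)3 (10 mol %), benzene/EtOH, rt
Reagents that add atoms: none
Why: Homogeneous hydrogenation, in which RhCl(PPh3)3 saturates 1,1-disubstituted alkenes with little double-bond migration so the benzylic, allylic C4–H is not scrambled, no new stereocentre arises, and acting before the deoxygenation removes the alkene that could let the later C3 radical trigger a 1,2-vinyl shift to a benzylic C4 radical.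

**Step 12**
Reactants: 18 bis(isopropyl) diol
Product: 20 bis(S-methyl xanthate) of 18 (O-C(=S)SMe on C3 and C3′), via disodium bis(xanthate) 19 (not isolated)
Conditions: NaH, imidazole (cat.), THF, 0 °C → rt; CS2; MeI
Reagents that add atoms: carbon disulfide, S=C=S; iodomethane, CI
Why: Xanthate formation, the first half of the Barton–McCombie deoxygenation, in which the sodium alkoxides of these menthol-like secondary alcohols add to CS2 and the dithiocarbonate salts are S-methylated in the same flask without breaking any bond to a stereocentre.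

**Step 13**
Reactants: 20 bis(xanthate)
Product: 21 (1S,4S,1′S,4′S)-4,4′-diisopropyl-7,7′-dimethoxy-1,1′,6,6′-tetramethyl-1,1′,2,2′,3,3′,4,4′-octahydro-8,8′-binaphthalene
Conditions: Bu3SnH (4 equiv), AIBN (0.2 equiv), toluene, 110 °C
Reagents that add atoms: none
Why: Barton–McCombie radical deoxygenation, in which the stannyl radical adds to C=S, the C3–O bond fragments to a secondary radical that has no β-leaving group or nearby alkene and simply takes hydrogen from Bu3SnH, erasing the C3 centres and leaving C1 and C4 untouched.

**Step 14**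
Reactants: 21 dimethyl ether
Product: 22 target, (1S,4S,1′S,4′S)-4,4′-diisopropyl-1,1′,6,6′-tetramethyl-1,1′,2,2′,3,3′,4,4′-octahydro-8,8′-binaphthalene-7,7′-diol
Conditions: BBr3 (6 equiv), CH2Cl2, −78 → 0 °C; H2O
Reagents that add atoms: none
Why: Lewis-acid aryl methyl ether cleavage, in which BBr3 binds the twisted methoxy oxygens and bromide removes the methyl groups by SN2 attack at low temperature, conditions that do not ionise the benzylic centres, so the bis-phenol is released with all four stereocentres intact.

**Compound list**
1 | 5-bromo-2-methylanisole | COc1cc(Br)ccc1C | starting material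
2 | (6-bromo-2-methoxy-3-methylphenyl)lithium | COc1c([Li])c(Br)ccc1C | intermediate
3 | 1-bromo-2-iodo-3-methoxy-4-methylbenzene | COc1c(I)c(Br)ccc1C | intermediate
4 | 2,2′-dibromo-6,6′-dimethoxy-5,5′-dimethylbiphenyl | COc1c(C)ccc(Br)c1-c1c(OC)c(C)ccc1Br | intermediate
5 | 2,2′-dilithio-6,6′-dimethoxy-5,5′-dimethylbiphenyl | COc1c(C)ccc([Li])c1-c1c(OC)c(C)ccc1[Li] | intermediate
6 | 6,6′-dimethoxy-5,5′-dimethylbiphenyl-2,2′-dicarbaldehyde | COc1c(C)ccc(C=O)c1-c1c(OC)c(C)ccc1C=O | intermediate
7 | S-ethyl 2-(diethoxyphosphoryl)ethanethioate | CCSC(=O)CP(=O)(OCC)OCC | starting material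
8 | bis[(E)-enethioate] | COc1c(C)ccc(/C=C/C(=O)SCC)c1-c1c(OC)c(C)ccc1/C=C/C(=O)SCC | intermediate
9 | methylmagnesium bromide | C[Mg]Br | starting material
10 | bis[(S)-3-arylbutanethioate] | COc1c(C)ccc([C@@H](C)CC(=O)SCC)c1-c1c(OC)c(C)ccc1[C@@H](C)CC(=O)SCC | intermediate
11 | bis[(S)-3-arylbutan-1-ol] | COc1c(C)ccc([C@@H](C)CCO)c1-c1c(OC)c(C)ccc1[C@@H](C)CCO | intermediate
12 | C4a,C4a′-dibromo diol | COc1c(C)cc(Br)c([C@@H](C)CCO)c1-c1c(OC)c(C)cc(Br)c1[C@@H](C)CCO | intermediate
13 | 2-methylprop-1-enylboronic acid pinacol ester | CC(C)=CB1OC(C)(C)C(C)(C)O1 | starting material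
14 | bis(2-methylprop-1-enyl) diol | COc1c(C)cc(C=C(C)C)c([C@@H](C)CCO)c1-c1c(OC)c(C)cc(C=C(C)C)c1[C@@H](C)CCO | intermediate
15 | biaryl dialdehyde (key-step precursor) | COc1c(C)cc(C=C(C)C)c([C@@H](C)CC=O)c1-c1c(OC)c(C)cc(C=C(C)C)c1[C@@H](C)CC=O | intermediate
16 | bis[chloro(methyl)aluminium] alkoxide of 17 | COc1c(C)cc2c(c1-c1c(OC)c(C)cc3c1[C@@H](C)C[C@H](O[Al](C)Cl)[C@H]3C(C)=C)[C@@H](C)C[C@H](O[Al](C)Cl)[C@H]2C(C)=C | intermediate
17 | bis(3-hydroxy-4-isopropenyl) tetralin dimer, dimethyl ether (key-step product) | COc1c(C)cc2c(c1-c1c(OC)c(C)cc3c1[C@@H](C)C[C@H](O)[C@H]3C(C)=C)[C@@H](C)C[C@H](O)[C@H]2C(C)=C | intermediate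
18 | bis(3-hydroxy-4-isopropyl) tetralin dimer, dimethyl ether | COc1c(C)cc2c(c1-c1c(OC)c(C)cc3c1[C@@H](C)C[C@H](O)[C@H]3C(C)C)[C@@H](C)C[C@H](O)[C@H]2C(C)C | intermediate
19 | disodium bis(xanthate) of 18 | COc1c(C)cc2c(c1-c1c(OC)c(C)cc3c1[C@@H](C)C[C@H](OC(=S)[S-])[C@H]3C(C)C)[C@@H](C)C[C@H](OC(=S)[S-])[C@H]2C(C)C.[Na+].[Na+] | intermediate
20 | bis(S-methyl xanthate) of 18 | COc1c(C)cc2c(c1-c1c(OC)c(C)cc3c1[C@@H](C)C[C@H](OC(=S)SC)[C@H]3C(C)C)[C@@H](C)C[C@H](OC(=S)SC)[C@H]2C(C)C | intermediate
21 | dimethyl ether of the target | COc1c(C)cc2c(c1-c1c(OC)c(C)cc3c1[C@@H](C)CC[C@H]3C(C)C)[C@@H](C)CC[C@H]2C(C)C | intermediate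
22 | CNP0152871.1, 8,8′-dimer of (1S,4S)-7-hydroxycalamenene | Cc1cc2c(c(-c3c(O)c(C)cc4c3[C@@H](C)CC[C@H]4C(C)C)c1O)[C@@H](C)CC[C@H]2C(C)C | target

**Total step count:** 14
**Longest linear sequence:** 14 steps (from 1)

**Three steps most likely to fail**

Step 10. The likely failure is poor facial selectivity at C4. Relief of peri strain with C5–H may let the alkene react with C11 pseudoaxial, which would put the isopropenyl group trans to the C1 methyl. The fallback sets out from 17, together with whatever C3 or C4 epimers accompany it, and hands control of C4 to a substrate-directed hydrogenation.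
- Dess–Martin oxidation should give the bis(β,γ-unsaturated 3-ketone) F1, in which C4 is configurationally labile.
- KHMDS and PhNTf2 (THF, −78 °C) should enolise toward the benzylic, allylic C4–H and give the bis(dienyl triflate) F2.
- Pd(OAc)2, PPh3, HCO2H and Et3N (DMF, 60 °C) should replace C–OTf by C–H and give the bis(4-isopropenyl-1,2-dihydronaphthalene) F3.
- Hydrogenation over Pd/C (EtOAc, rt) should saturate both alkenes of each half. Hydrogen should reach C4 from the face opposite the pseudoaxial C1 methyl, which places the isopropyl group cis to it.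
- The sequence comes back to the route at 21.

Step 5. Three processes may interfere. The stereogenic axis may erode catalyst control in the mismatched atropisomer. Turnover may be slow on the ortho-aryl-hindered acceptor. After the first addition, the second acceptor arm may capture the product by an intramolecular Michael reaction. The fallback sets out from 8 and replaces catalyst control by a covalently bound auxiliary, whose diastereomers can be purified.
- LiOH (THF/H2O) should give the bis(cinnamic acid) F4.
- Pivaloyl chloride and Et3N, then (S)-4-phenyl-1,3-oxazolidin-2-one and LiCl, should give the bis(N-enoyl oxazolidinone) F5.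
- MeMgBr with CuBr·SMe2 (THF/Me2S, −40 → −10 °C) should add methyl anti to the phenyl group of the chelated s-cis imide and give the bis[(S)-β-methyl imide] F6.
- LiBH4 (Et2O, a little water) should cleave the auxiliary reductively.
- The sequence comes back to the route at 11.

Step 2. Coupling at the doubly flanked C–I bond may be sluggish. At the temperature needed, hydrodeiodination and loss of selectivity over C–Br may compete. The fallback sets out from 1 and moves the coupling to an electron-poor partner that carries no bromine.
- n-BuLi then DMF should give 3-methoxy-4-methylbenzaldehyde F7.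
- In situ protection as the α-amino alkoxide with lithium N,N,N′-trimethylethylenediamide, ortho-lithiation with n-BuLi between the two directing groups and an iodine quench should give 2-iodo-3-methoxy-4-methylbenzaldehyde F8.
- Ullmann coupling (Cu bronze, DMF, 120 °C) is accelerated by the ortho-formyl group.
- The sequence comes back to the route at 6.

**Further compounds**
F1 | step 10 | bis(4-isopropenyl-3-ketone), C4 labile | COc1c(C)cc2c(c1-c1c(OC)c(C)cc3c1[C@@H](C)CC(=O)C3C(C)=C)[C@@H](C)CC(=O)C2C(C)=C
F2 | step 10 | bis(dienyl triflate) | COc1c(C)cc2c(c1-c1c(OC)c(C)cc3c1[C@@H](C)CC(OS(=O)(=O)C(F)(F)F)=C3C(C)=C)[C@@H](C)CC(OS(=O)(=O)C(F)(F)F)=C2C(C)=C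
F3 | step 10 | bis(4-isopropenyl-1,2-dihydronaphthalene) | COc1c(C)cc2c(c1-c1c(OC)c(C)cc3c1[C@@H](C)CC=C3C(C)=C)[C@@H](C)CC=C2C(C)=C
F4 | step 5 | bis[(E)-cinnamic acid] | COc1c(C)ccc(/C=C/C(=O)O)c1-c1c(OC)c(C)ccc1/C=C/C(=O)O
F5 | step 5 | bis[(S)-4-phenyl N-enoyl oxazolidinone] | COc1c(C)ccc(/C=C/C(=O)N2[C@H](COC2=O)c2ccccc2)c1-c1c(OC)c(C)ccc1/C=C/C(=O)N1[C@H](COC1=O)c1ccccc1
F6 | step 5 | bis[(S)-3-arylbutanoyl (S)-4-phenyl oxazolidinone] | COc1c(C)ccc([C@@H](C)CC(=O)N2[C@H](COC2=O)c2ccccc2)c1-c1c(OC)c(C)ccc1[C@@H](C)CC(=O)N1[C@H](COC1=O)c1ccccc1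
F7 | step 2 | 3-methoxy-4-methylbenzaldehyde | COc1cc(C=O)ccc1C
F8 | step 2 | 2-iodo-3-methoxy-4-methylbenzaldehyde | COc1c(I)c(C=O)ccc1C
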